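**Assumptions:** The target has no sp³ stereocentres; its only stereochemistry is the two E trisubstituted alkenes, which come from (2E,6E)-farnesol and are never touched. I assume the 4-OH of the catechol (para to the ester, more acidic) is alkylated preferentially over the 3-OH.

## Retrosynthesis
1. The phthalide lactone is formed last: NaBH4 reduces an ortho-formyl methyl benzoate and the resulting CH2OH closes onto the ester.
2. The ortho CHO comes from Mg-mediated (Casnati–Skattebøl) formylation of the only free phenol, at C2 between OH and CO2Me.
3. The aryl ether comes from SN2 of commercial methyl 3,4-dihydroxy-5-methoxybenzoate with an 11-acetoxy-10,11-dihydrofarnesyl chloride.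
4. That chloride comes from (E,E)-farnesol by terminal bromohydrin formation, hydride opening to the tertiary alcohol, allylic chlorination, and tertiary acetylation.
5. The only ring formed is the lactone, at the end; the benzene ring is commercial.

## Route

**Step 1**
Reactants: 1 (2E,6E)-farnesol
Product: 2 (2E,6E)-farnesyl acetate
Conditions: Ac2O, pyridine, cat. DMAP, CH2Cl2, 0 °C → rt
Reagents that add atoms: acetic anhydride, CC(=O)OC(C)=O
Why: Acetylation protects the allylic alcohol and inductively deactivates the 2,3-alkene for the next step (acylation).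

**Step 2**
Reactants: 2 farnesyl acetate
Product: 3 (2E,6E)-10-bromo-11-hydroxy-3,7,11-trimethyldodeca-2,6-dienyl acetate (10,11-bromohydrin)
Conditions: NBS, THF/H2O (3:1), 0 °C, then chromatography to remove regioisomers
Reagents that add atoms: N-bromosuccinimide, O=C1CCC(=O)N1Br; water, O
Why: Halohydrin formation is Markovnikov (Br on C10, OH on the tertiary C11) and favours the terminal alkene, the most remote from the acetate. The new C10 stereocentre is formed as a mixture but is destroyed in step 3.

**Step 3**
Reactants: 3 bromohydrin
Product: 4 (2E,6E)-3,7,11-trimethyldodeca-2,6-diene-1,11-diol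
Conditions: LiAlH4 (3 equiv), THF, 0 °C → 65 °C
Reagents that add atoms: none (LiAlH4 only delivers H)
Why: LiAlH4 cleaves the acetate. The tertiary alkoxide closes to the 10,11-epoxide, and hydride attacks the less hindered C10 to give the tertiary alcohol (net terminal Markovnikov hydration). The C10 stereocentre is lost and the alkenes are untouched.

**Step 4**
Reactants: 4 diol
Product: 5 (6E,10E)-12-chloro-2,6,10-trimethyldodeca-6,10-dien-2-ol
Conditions: MsCl, 2,4,6-collidine, LiCl, DMF, 0 °C
Reagents that add atoms: lithium chloride, [Li+].[Cl-]
Why: Collington–Meyers chlorination. The primary allylic alcohol forms a mesylate that chloride displaces by SN2 at the primary carbon, so E geometry is kept. The hindered tertiary alcohol is not mesylated.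

**Step 5**
Reactants: 5 chloro-alcohol
Product: 6 (6E,10E)-12-chloro-2,6,10-trimethyldodeca-6,10-dien-2-yl acetate
Conditions: Ac2O (5 equiv), Et3N, DMAP (0.2 equiv), CH2Cl2, rt → 40 °C
Reagents that add atoms: acetic anhydride, CC(=O)OC(C)=O
Why: DMAP-catalysed acylation of the tertiary alcohol. It is done now, before the free phenol is present, so the phenol is never acetylated.

**Step 6**
Reactants: 6 allylic chloride; 7 methyl 3,4-dihydroxy-5-methoxybenzoate (1.3 equiv)
Product: 8 methyl 4-{[(2E,6E)-11-acetoxy-3,7,11-trimethyldodeca-2,6-dien-1-yl]oxy}-3-hydroxy-5-methoxybenzoate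
Conditions: K2CO3 (1.1 equiv), NaI (0.2 equiv), DMF, 40 °C
Reagents that add atoms: none (the base and catalyst are not incorporated)
Why: Williamson O-alkylation through the more acidic 4-phenoxide, para to the ester, leaves the 3-OH free. NaI converts the chloride in situ to the iodide, and SN2 at the primary allylic carbon retains E geometry.

**Step 7**
Reactants: 8 phenol ester
Product: 9 methyl 4-{[(2E,6E)-11-acetoxy-3,7,11-trimethyldodeca-2,6-dien-1-yl]oxy}-2-formyl-3-hydroxy-5-methoxybenzoate
Conditions: MgCl2 (2 equiv), Et3N (4 equiv), (CH2O)n (7 equiv), MeCN, reflux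
Reagents that add atoms: paraformaldehyde, C=O (supplies the CHO carbon and oxygen)
Why: Casnati–Skattebøl ortho-formylation. The Mg phenoxide delivers formaldehyde to the ortho position, and C2 is the only free ortho position (C4 is blocked by the ether). The acetate, the allyl ether and the alkenes survive these mild basic conditions.

**Step 8**
Reactants: 9 formyl ester
Product: 10 Farnesylemefuranone F
Conditions: NaBH4, THF/MeOH, 0 °C; then 1 M HCl (aq), 0 °C → rt (or cat. PPTS, CH2Cl2)
Reagents that add atoms: none (NaBH4 only delivers H)
Why: The aldehyde is reduced chemoselectively to ArCH2O⁻/ArCH2OH. It attacks the ortho methyl ester intramolecularly and expels MeOH, forming the five-membered phthalide. No new stereocentre is made, and the tertiary acetate and E,E-alkenes are untouched.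

## Compound list
1 | (2E,6E)-farnesol | OC/C=C(\C)CC/C=C(\C)CCC=C(C)C | starting material
2 | (2E,6E)-farnesyl acetate | CC(=O)OC/C=C(\C)CC/C=C(\C)CCC=C(C)C | intermediate
3 | (2E,6E)-10-bromo-11-hydroxy-10,11-dihydrofarnesyl acetate (C10 epimeric mixture) | CC(=O)OC/C=C(\C)CC/C=C(\C)CCC(Br)C(C)(C)O | intermediate
4 | (2E,6E)-3,7,11-trimethyldodeca-2,6-diene-1,11-diol | OC/C=C(\C)CC/C=C(\C)CCCC(C)(C)O | intermediate
5 | (6E,10E)-12-chloro-2,6,10-trimethyldodeca-6,10-dien-2-ol | ClC/C=C(\C)CC/C=C(\C)CCCC(C)(C)O | intermediate
6 | (6E,10E)-12-chloro-2,6,10-trimethyldodeca-6,10-dien-2-yl acetate | ClC/C=C(\C)CC/C=C(\C)CCCC(C)(C)OC(C)=O | intermediate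
7 | methyl 3,4-dihydroxy-5-methoxybenzoate | COC(=O)c1cc(OC)c(O)c(O)c1 | starting material
8 | 4-O-(11-acetoxy-10,11-dihydrofarnesyl) ether of 7 | COC(=O)c1cc(OC)c(OC/C=C(\C)CC/C=C(\C)CCCC(C)(C)OC(C)=O)c(O)c1 | intermediate
9 | 2-formyl derivative of 8 | COC(=O)c1cc(OC)c(OC/C=C(\C)CC/C=C(\C)CCCC(C)(C)OC(C)=O)c(O)c1C=O | intermediate
10 | Farnesylemefuranone F | COc1cc2c(c(O)c1OC/C=C(\C)CC/C=C(\C)CCCC(C)(C)OC(C)=O)COC2=O | target

## Totals
Total steps: 8. Longest linear sequence: 8 (farnesol → 2 → 3 → 4 → 5 → 6 → 8 → 9 → 10).

## Three steps most likely to fail
1. **Step 2 (terminal bromohydrin).** The terminal alkene is only moderately selective over the 6,7-alkene, so yields are about 35–45% with regioisomers.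
   - Fallback: build the chain convergently. Negishi Zr-catalysed carboalumination/iodination of a terminal alkyne carrying the Me2C(OAc) terminus gives the E-vinyl iodide. Negishi coupling with an (E)-homogeranyl zinc reagent then assembles the C6=C7 alkene, avoiding polyene oxidation.
2. **Step 6 (catechol regioselectivity).** Some 3-O-alkylation or dialkylation may occur because the 4-OH is flanked by OH and OMe.
   - Fallback: use the phthalide-first order. Form 4,5-dihydroxy-6-methoxyphthalide from catechol 7, then alkylate its more acidic 5-OH (para to the lactone carbonyl; the 4-OH is hindered by the peri CH2).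
3. **Step 7 (ortho-formylation).** The phenol is deactivated by the ester, and C2 is crowded (flanked by CO2Me and OH), which may give low conversion.
   - Fallback: use a directed ortho-metalation route. Convert the 3-OH to an O-MOM ether (or carbamate) and the acid to a diethylamide, with the 4-OH temporarily benzyl-protected. Lithiate at C2, between the two directing groups, and quench with DMF. Then reduce and lactonize, deprotect, and alkylate with chloride 6.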